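**Plan**

- The first cut is the C3–C4 bond of pyranone ring C. C3 (tertiary carbinol bearing ring B) sits next to C4 (ketone on ring A, ortho to the ring oxygen O1), so the two form an α-ketol, the retron of a benzoin reaction. The precursor is keto-aldehyde 9, in which the O1–C2 unit tethers the ring-B aryl ketone (future C3) to a salicylaldehyde carbon (future C4).
- The next cuts are the O1–C2 ether bond (phenol 8 + bromoketone 6), then the aryl–prenyl, CH2–Br and aryl–Br bonds of the ring-B piece. These lead back to commercial 2',3'-dihydroxy-4'-methoxyacetophenone 1 and 2,4-dihydroxybenzaldehyde 7.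
- Forward: ring B is decorated (bromination, silylation, Stille prenylation, α-bromination) and joined to ring A by Williamson etherification. Ring C is closed last by a carbene-catalysed crossed benzoin cyclization, and the three silyl ethers are then removed with fluoride.
- Stereochemistry: the only stereocentre, C3 (S), is created in the ring closure under control of a chiral triazolylidene catalyst. It is quaternary, so no later step can epimerize it by enolization.
- Silyl ethers (TBS on the catechol, TIPS on the 7-OH) are used because buffered fluoride removes them without touching the prenyl alkene or the acid- and base-sensitive α-ketol.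

Key step: step 7

Assumption: the sense of induction of the aminoindanol-derived triazolium catalyst on this substrate is not predicted here; both antipodes are commercial, and the route is written for the antipode that directs the acyl-anion carbon to the Re face of the ketone (3S product), to be assigned on the first run.

**Route**

Step 1
Reactants: 1 1-(2,3-dihydroxy-4-methoxyphenyl)ethan-1-one
Product: 2 1-(5-bromo-2,3-dihydroxy-4-methoxyphenyl)ethan-1-one
Conditions: Br2 (1.0 equiv), NaOAc, AcOH, rt
Reagents that add atoms: bromine, BrBr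
Why: Electrophilic aromatic bromination should go to C5, which is para to the 2-OH, ortho to the OMe and meta to the acetyl group, whereas the only other free position (C6) is ortho to the deactivating acetyl group; the acetate buffer suppresses acid-catalysed side-chain bromination.

Step 2
Reactants: 2 1-(5-bromo-2,3-dihydroxy-4-methoxyphenyl)ethan-1-one
Product: 3 1-[5-bromo-2,3-bis(tert-butyldimethylsilyloxy)-4-methoxyphenyl]ethan-1-one
Conditions: TBSCl (2.5 equiv), imidazole, DMAP (cat.), DMF, rt to 40 °C
Reagents that add atoms: tert-butyldimethylsilyl chloride (TBSCl), CC(C)(C)[Si](C)(C)Cl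
Why: Standard imidazole-promoted silylation of both phenols, with DMAP and gentle warming to bring in the hydrogen-bonded 2-OH, masks the catechol as ethers that tolerate the coupling and enolization steps and leave with fluoride.

Step 3
Reactants: 3 1-[5-bromo-2,3-bis(tert-butyldimethylsilyloxy)-4-methoxyphenyl]ethan-1-one
Product: 4 1-[2,3-bis(tert-butyldimethylsilyloxy)-4-methoxy-5-(3-methylbut-2-en-1-yl)phenyl]ethan-1-one
Conditions: tributyl(3-methylbut-2-en-1-yl)stannane, Pd(PPh3)4 (cat.), DMF, 100 °C
Reagents that add atoms: tributyl(3-methylbut-2-en-1-yl)stannane, CCCC[Sn](CCCC)(CCCC)CC=C(C)C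
Why: Stille coupling (oxidative addition of zerovalent palladium into the aryl C–Br bond, allyl transfer from tin, reductive elimination at the less hindered allyl terminus) should give the linear prenyl arene under neutral, fluoride-free conditions that spare the aryl silyl ethers and the methyl ketone.

Step 4
Reactants: 4 1-[2,3-bis(tert-butyldimethylsilyloxy)-4-methoxy-5-(3-methylbut-2-en-1-yl)phenyl]ethan-1-one
Product: 6 2-bromo-1-[2,3-bis(tert-butyldimethylsilyloxy)-4-methoxy-5-(3-methylbut-2-en-1-yl)phenyl]ethan-1-one, via trimethylsilyl enol ether 5 (not isolated)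
Conditions: TMSOTf, Et3N, CH2Cl2, 0 °C; then NBS, NaHCO3, THF, −78 °C
Reagents that add atoms: N-bromosuccinimide (NBS), O=C1CCC(=O)N1Br; trimethylsilyl trifluoromethanesulfonate (TMSOTf), C[Si](C)(C)OS(=O)(=O)C(F)(F)F (its silyl group stays only in intermediate 5)
Why: Soft enolization to the silyl enol ether followed by bromination with NBS is a regiospecific, acid-free α-bromination, and at −78 °C the enol ether should be far more nucleophilic than the trisubstituted prenyl alkene or the ring, so only the CH3 group is brominated.

Step 5
Reactants: 7 2,4-dihydroxybenzaldehyde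
Product: 8 2-hydroxy-4-(triisopropylsilyloxy)benzaldehyde
Conditions: TIPSCl (1.05 equiv), imidazole, CH2Cl2, 0 °C
Reagents that add atoms: triisopropylsilyl chloride (TIPSCl), CC(C)[Si](Cl)(C(C)C)C(C)C
Why: Selective silylation of the 4-OH is expected because the 2-OH is deactivated by its hydrogen bond to the aldehyde, and the bulky TIPS ether para to the formyl group should survive the later carbonate alkylation.

Step 6
Reactants: 8 2-hydroxy-4-(triisopropylsilyloxy)benzaldehyde; 6 2-bromo-1-[2,3-bis(tert-butyldimethylsilyloxy)-4-methoxy-5-(3-methylbut-2-en-1-yl)phenyl]ethan-1-one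
Product: 9 2-{2-[2,3-bis(tert-butyldimethylsilyloxy)-4-methoxy-5-(3-methylbut-2-en-1-yl)phenyl]-2-oxoethoxy}-4-(triisopropylsilyloxy)benzaldehyde
Conditions: K2CO3, acetone, 0 °C to rt, prompt work-up
Reagents that add atoms: none
Why: Williamson etherification of the acidic salicylaldehyde phenol with the highly reactive phenacyl-type bromide proceeds at or below room temperature, where the product keto-aldehyde should not yet undergo base-induced aldol (Rap–Stoermer) cyclization.

Step 7
Reactants: 9 2-{2-[2,3-bis(tert-butyldimethylsilyloxy)-4-methoxy-5-(3-methylbut-2-en-1-yl)phenyl]-2-oxoethoxy}-4-(triisopropylsilyloxy)benzaldehyde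
Product: 10 (3S)-3-[2,3-bis(tert-butyldimethylsilyloxy)-4-methoxy-5-(3-methylbut-2-en-1-yl)phenyl]-3-hydroxy-7-(triisopropylsilyloxy)chroman-4-one
Conditions: 2-(pentafluorophenyl)-5a,10b-dihydro-4H,6H-indeno[2,1-b][1,2,4]triazolo[4,3-d][1,4]oxazin-2-ium tetrafluoroborate (antipode giving 3S, 10 mol %), Et3N (10 mol %), toluene, rt, Ar
Reagents that add atoms: none
Why: Et3N deprotonates the triazolium salt to the carbene, which adds to the aldehyde carbon (future C4) and after proton transfer gives the Breslow enaminol, an acyl-anion equivalent that attacks the tethered ketone carbon (future C3); proton transfer and loss of the carbene then release the α-ketol and close the catalytic cycle. The closest known reaction type is the enantioselective carbene-catalysed intramolecular crossed aldehyde–ketone benzoin cyclization of 2-(2-oxo-2-arylethoxy)benzaldehydes to 3-aryl-3-hydroxychroman-4-ones. Ring C is closed in a 6-exo-trig mode, the attacked ketone C=O lying outside the six-membered ring that forms. The C3 stereocentre is set under catalyst control: the indane backbone blocks one face of the enaminol, and a hydrogen bond from the enaminol OH to the ketone oxygen orients the ketone so that its Re face is attacked, which gives the 3S ketol. The step needs the aldehyde as donor and the ketone as acceptor, which is secured because only the aldehyde can form the enaminol and the six-membered intramolecular closure should outrun aldehyde dimerization. It also needs the carbene pathway to outrun enolization of the O–CH2–C=O unit and aldol closure to a benzofuran, which is addressed by the acidic N-pentafluorophenyl triazolium, since it allows a weak amine base in catalytic amount.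

Step 8
Reactants: 10 (3S)-3-[2,3-bis(tert-butyldimethylsilyloxy)-4-methoxy-5-(3-methylbut-2-en-1-yl)phenyl]-3-hydroxy-7-(triisopropylsilyloxy)chroman-4-one
Product: 11 (3S)-3-[2,3-dihydroxy-4-methoxy-5-(3-methylbut-2-en-1-yl)phenyl]-3,7-dihydroxychroman-4-one
Conditions: TBAF (3.3 equiv), AcOH (3.5 equiv), THF, 0 °C to rt, Ar
Reagents that add atoms: none
Why: Fluoride-driven cleavage of the three aryl silyl ethers, buffered with acetic acid and run under argon, should free the phenols without α-ketol rearrangement, catechol oxidation or any change at the prenyl alkene, and the quaternary C3 centre is untouched.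

**Compound list**

1 | 1-(2,3-dihydroxy-4-methoxyphenyl)ethan-1-one | CC(=O)c1ccc(OC)c(O)c1O | starting material
2 | 1-(5-bromo-2,3-dihydroxy-4-methoxyphenyl)ethan-1-one | CC(=O)c1cc(Br)c(OC)c(O)c1O | intermediate
3 | 1-[5-bromo-2,3-bis(tert-butyldimethylsilyloxy)-4-methoxyphenyl]ethan-1-one | CC(=O)c1cc(Br)c(OC)c(O[Si](C)(C)C(C)(C)C)c1O[Si](C)(C)C(C)(C)C | intermediate
4 | 1-[2,3-bis(tert-butyldimethylsilyloxy)-4-methoxy-5-(3-methylbut-2-en-1-yl)phenyl]ethan-1-one | CC(=O)c1cc(CC=C(C)C)c(OC)c(O[Si](C)(C)C(C)(C)C)c1O[Si](C)(C)C(C)(C)C | intermediate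
5 | {1-[2,3-bis(tert-butyldimethylsilyloxy)-4-methoxy-5-(3-methylbut-2-en-1-yl)phenyl]ethenyloxy}trimethylsilane (not isolated) | C=C(O[Si](C)(C)C)c1cc(CC=C(C)C)c(OC)c(O[Si](C)(C)C(C)(C)C)c1O[Si](C)(C)C(C)(C)C | intermediate
6 | 2-bromo-1-[2,3-bis(tert-butyldimethylsilyloxy)-4-methoxy-5-(3-methylbut-2-en-1-yl)phenyl]ethan-1-one | BrCC(=O)c1cc(CC=C(C)C)c(OC)c(O[Si](C)(C)C(C)(C)C)c1O[Si](C)(C)C(C)(C)C | intermediate
7 | 2,4-dihydroxybenzaldehyde | O=Cc1ccc(O)cc1O | starting material
8 | 2-hydroxy-4-(triisopropylsilyloxy)benzaldehyde | O=Cc1ccc(O[Si](C(C)C)(C(C)C)C(C)C)cc1O | intermediate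
9 | 2-{2-[2,3-bis(tert-butyldimethylsilyloxy)-4-methoxy-5-(3-methylbut-2-en-1-yl)phenyl]-2-oxoethoxy}-4-(triisopropylsilyloxy)benzaldehyde | O=Cc1ccc(O[Si](C(C)C)(C(C)C)C(C)C)cc1OCC(=O)c1cc(CC=C(C)C)c(OC)c(O[Si](C)(C)C(C)(C)C)c1O[Si](C)(C)C(C)(C)C | intermediate
10 | (3S)-3-[2,3-bis(tert-butyldimethylsilyloxy)-4-methoxy-5-(3-methylbut-2-en-1-yl)phenyl]-3-hydroxy-7-(triisopropylsilyloxy)chroman-4-one | COc1c(CC=C(C)C)cc([C@]2(O)COc3cc(O[Si](C(C)C)(C(C)C)C(C)C)ccc3C2=O)c(O[Si](C)(C)C(C)(C)C)c1O[Si](C)(C)C(C)(C)C | intermediate
11 | (3S)-3-[2,3-dihydroxy-4-methoxy-5-(3-methylbut-2-en-1-yl)phenyl]-3,7-dihydroxychroman-4-one | COc1c(CC=C(C)C)cc([C@]2(O)COc3cc(O)ccc3C2=O)c(O)c1O | target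

**Step count**

Total steps: 8. Longest linear sequence: 7 steps (steps 1, 2, 3, 4, 6, 7, 8); step 5 is a one-step side branch.

**Steps most likely to fail**

1. Step 7. The hindered, electron-rich ortho-silyloxy aryl ketone may accept the acyl anion slowly. Base-mediated enolization and aldol closure onto the aldehyde could then compete with carbene turnover, and facial discrimination could be too low for a single enantiomer. Fallback, from 9 back to 10: the cyclization would be run with the small, more reactive achiral precatalyst 2-(pentafluorophenyl)-6,7-dihydro-5H-pyrrolo[2,1-c][1,2,4]triazol-2-ium tetrafluoroborate and Et3N in toluene. This should give the racemic ketol, rac-3-[2,3-bis(tert-butyldimethylsilyloxy)-4-methoxy-5-(3-methylbut-2-en-1-yl)phenyl]-3-hydroxy-7-(triisopropylsilyloxy)chroman-4-one F1. Stereocontrol would then come from separation instead of from the catalyst: the enantiomers would be resolved by preparative chromatography on a polysaccharide chiral stationary phase, and the (S) enantiomer is 10, which continues into step 8.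

2. Step 3. Allyl transposition during transmetalation or reductive elimination could deliver the branched 1,1-dimethylallyl isomer alongside the prenyl group, and oxidative addition into the electron-rich aryl bromide could be slow. Fallback, from 3 back to 4: Stille coupling with allyltributylstannane (Pd(PPh3)4, DMF, 100 °C), where transposition cannot change the product, would give 1-[5-allyl-2,3-bis(tert-butyldimethylsilyloxy)-4-methoxyphenyl]ethan-1-one F2. Cross-metathesis of F2 with excess 2-methylbut-2-ene and second-generation Grubbs catalyst, RuCl2(=CHPh)(PCy3)(H2IMes), in CH2Cl2 at 40 °C would then turn the allyl group into the prenyl group and return to 4.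

3. Step 6. Silyl transfer from the 2'-oxygen of 6 to the phenoxide, followed by intramolecular displacement of bromide (closure to a benzofuran-3-one), or base-induced aldol cyclization of the product, could consume material. Fallback, from 6 back to 9, forming the same ether bond without a free phenoxide: displacement of bromide with HCO2Na (DMF, rt) would give the formate ester 2-[2,3-bis(tert-butyldimethylsilyloxy)-4-methoxy-5-(3-methylbut-2-en-1-yl)phenyl]-2-oxoethyl formate F3. Mild methanolysis (NaHCO3, MeOH, 0 °C) would give the α-hydroxy ketone 1-[2,3-bis(tert-butyldimethylsilyloxy)-4-methoxy-5-(3-methylbut-2-en-1-yl)phenyl]-2-hydroxyethan-1-one F4. Mitsunobu etherification of F4 with phenol 8 (PPh3, DIAD, THF, 0 °C) would then give 9.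

**Further compounds**

F1 | step 7 | rac-3-[2,3-bis(tert-butyldimethylsilyloxy)-4-methoxy-5-(3-methylbut-2-en-1-yl)phenyl]-3-hydroxy-7-(triisopropylsilyloxy)chroman-4-one | COc1c(CC=C(C)C)cc(C2(O)COc3cc(O[Si](C(C)C)(C(C)C)C(C)C)ccc3C2=O)c(O[Si](C)(C)C(C)(C)C)c1O[Si](C)(C)C(C)(C)C
F2 | step 3 | 1-[5-allyl-2,3-bis(tert-butyldimethylsilyloxy)-4-methoxyphenyl]ethan-1-one | CC(=O)c1cc(CC=C)c(OC)c(O[Si](C)(C)C(C)(C)C)c1O[Si](C)(C)C(C)(C)C
F3 | step 6 | 2-[2,3-bis(tert-butyldimethylsilyloxy)-4-methoxy-5-(3-methylbut-2-en-1-yl)phenyl]-2-oxoethyl formate | O=COCC(=O)c1cc(CC=C(C)C)c(OC)c(O[Si](C)(C)C(C)(C)C)c1O[Si](C)(C)C(C)(C)C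
F4 | step 6 | 1-[2,3-bis(tert-butyldimethylsilyloxy)-4-methoxy-5-(3-methylbut-2-en-1-yl)phenyl]-2-hydroxyethan-1-one | OCC(=O)c1cc(CC=C(C)C)c(OC)c(O[Si](C)(C)C(C)(C)C)c1O[Si](C)(C)C(C)(C)C
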